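Compound numbers used throughout: 1–18, fixed in the order of the steps below; 18 is the target.

## Analysis of the target

The target 18 is a flavone, a 4H-chromen-4-one in which benzo ring A is fused to pyranone ring C and C2 carries a 2-hydroxy-6-methoxyphenyl group (ring B). Ring A is fully substituted: C5, C7 and C8 bear methoxy groups, C6 bears the only free hydroxyl of that ring, and C4a and C8a are the fusion atoms. There is no stereocentre, and although the C2–C1' bond is flanked by two ortho substituents its rotation is not expected to be frozen, so the problem is one of regiochemistry and of telling oxygens apart. Three groups are sensitive: the 5-methoxy group peri to the C4 carbonyl, which is the ether most easily lost to Lewis acids; the electron-rich ring A, whose 6-OH lies para to O1 and is oxidisable under basic aerobic conditions; and the pyranone, which strong nucleophiles open. The difficulty is that exactly one of the four ring A oxygens, the one at C6 between two methoxy groups, must end up free, whereas a late selective demethylation would strike C5 instead; on ring B the 2'-OH must in addition be kept distinct from the 6'-OMe, and the di-ortho substitution hinders bond formation next to C1'. The strategy rests on the para relationship of O6 and O1 across ring A: C6 and C8a are the two oxygenated carbons of a hydroquinone, and C4a is the only ring A carbon bonded to carbon. Ring A is therefore the reduced form of a 1,4-benzoquinone, compound 5, with three methoxy groups and a single C–H, and that C–H carbon becomes C4a.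

## Retrosynthetic reasoning

**18 to 15 (O1–C2 and the 2'-O-acetyl bond).** Ring C is opened at O1–C2 and the 2'-hydroxyl is masked as its acetate, which leads back to the ortho-hydroxyaryl ynone 15. This cut removes only a C–O bond, and all carbons of the target are already in 15. In 15 only the C8a hydroxyl is ortho to the ynone carbonyl, so only it can close a ring. The forward step must close the six-membered ring (O1 to C2) and not the five-membered one (O1 to C3), which direct phenoxide attack on the alkyne can give. The closure is therefore routed through the amine adduct 16, where only addition–elimination at C2 is possible, and the acetate of the resulting flavone 17 is then cleaved by mild basic transesterification.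

**15 to 5 + 14 (C4–C4a).** This is the only carbon–carbon bond between ring A and the three-carbon bridge. Cutting it leaves ring A as a hydroquinone, which is the reduced form of quinone 5, and the bridge plus ring B as aldehyde 14. Cuts at C2–C1' or C3–C4 would leave a ring A piece with six different substituents whose oxygens would have to be told apart by protecting groups. With the C4–C4a cut the quinone oxidation level supplies the free 6-OH and the C8a hydroxyl without any protecting group on ring A. The forward reaction has to acylate 5 at its one unsubstituted carbon with the formyl carbon of 14 and return the ring to the hydroquinone level; a photochemical hydrogen abstraction followed by radical C–C bond formation does both.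

**5 to 4 to 1.** The second quinone oxygen is introduced by oxidation of phenol 4 at its free para position. The phenol oxygen is placed on 1 at C3, the position between two methoxy groups, by directed lithiation (aryllithium 2), borylation (boronate 3) and oxidation. The three methoxy groups of 1 are already in the positions that become C5, C7 and C8.

**14 to 13 to 11 + 12.** The aldehyde is taken back to the propargylic alcohol 13, because an activated alcohol is oxidised cleanly at the last moment and the sensitive aldehyde 14 is not carried through earlier steps. The C(sp)–C(aryl) bond of 13 is cut to aryl iodide 11 and propargyl alcohol 12, to be joined by a Sonogashira coupling.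

**11 to 10 to 9 to 7 to 6.** The iodine must sit at C2 of 6, between the two oxygens. Electrophilic iodination of 6 would go para to oxygen, so the position is reached by directed lithiation of the MOM ether 7 (aryllithium 8) and iodination to 9. The MOM group is then exchanged, via phenol 10, for the acetate of 11. An acetal or benzylic CH2 on the ring B oxygen would offer the excited quinone a weak C–H bond in the key step, a free hydroxyl ortho to the alkyne would add to it during the coupling, and the acetate comes off under the mild base used at the end.

## Alternatives that were turned down

Alternative 1: Ring C is cut at three bonds (C4a–C4, C4–C3 and O1–C2), leading to iodophenol A2, terminal arylalkyne A3 and carbon monoxide A4. In the forward key step a palladium-catalysed carbonylative coupling in a secondary amine would add A2 oxidatively, insert A4, join the acyl unit to A3 and close the pyranone. The product is A1, the 6,2'-dibenzyl ether of 18, and hydrogenolysis would finish the synthesis.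
- For it: it is the most convergent plan, C4 comes from a gas, ring C closes in the same operation with a secure ring size, and the reaction type is established for flavones. On precedent and on bonds formed per step it is stronger than the chosen route.
- Against it: A2 is a benzene with six different substituents. Its future 6-oxygen must be benzylated while the future O1 stays free, which means protecting the hydroxyl flanked by two methoxy groups in preference to the less hindered one, and then iodinating. Oxidative addition into a C–I bond flanked by OH and OMe on a ring with five donor groups is slow and is slowed further under A4. Both coupling partners are di-ortho-substituted. Direct coupling without insertion of A4 would close a five-membered oxygen ring instead of ring C. Two benzyl ethers must be removed at the end.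
- Comparison: the chosen route needs no ring A protecting group and no late hydrogenolysis, and reaches its ring A partner 5 in two steps. It pays for this with a less precedented C–C bond formation and a separate ring-closing step.

Alternative 2: Ring A is built by ring expansion: the C5–C6 bond is cut and the ring is traced back to the 4-alkenyl-4-hydroxycyclobutenone A6, made from dimethyl squarate A7 and the alkenyllithium A8, which carries the C4 carbinol and the ring B alkyne. In the forward key step heating opens the four-membered ring of A6 electrocyclically, the open form recloses by a six-electron electrocyclisation that forms C5–C6, and enolisation gives the hydroquinone A5.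
- For it: all six ring A substituents are fixed by construction, the hydroquinone with free O6 and O8a arises directly as in the chosen route, and the thermal step is well understood and needs no light. On certainty of the ring A substitution pattern and of the key step it is at least as strong.
- Against it: A5 has C4 at the alcohol level, as a silyl ether. That carbon must be desilylated and oxidised to the ketone level while the very electron-rich hydroquinone ring is free and would itself be oxidised first, so extra protection or redox steps follow. A8 is a β-methoxy alkenyllithium with a propargylic silyloxy group; it is laborious to make and prone to β-elimination. The whole carbon skeleton must be assembled linearly before the key step, and a benzyl group must still be removed at the end.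
- Comparison: the chosen route reaches the same hydroquinone pattern already at the ketone oxidation level and from a two-step quinone, in place of the better understood thermal key step.

Alternative 3: Ring A is folded from a polyketide-like chain held on a preformed 2-aryl-4-pyranone: the C4a–C5 bond is cut, leading to the keto ester A10. In the forward key step an excess of the base lithium bis(trimethylsilyl)amide A11 would generate the extended enolate and cause Claisen attack of the pyranone carbon (future C4a) on the ester carbon (future C5), giving the 5,7-dihydroxyflavone A9 after enolisation. Methylation of both phenols would then give A1, and hydrogenolysis would give 18.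
- For it: rings B and C are in place before the key step, and the 6-oxygen is differentiated from the start as its benzyl ether. On that point it is stronger than a route that would have to differentiate the oxygens late.
- Against it: A10 carries two different α-alkoxy groups on a β-keto ester chain attached to the pyranone and takes many steps to build. The polyanion has other ways to close, aldol closure onto the pyranone carbonyl among them. The chelated 5-OH of A9 methylates sluggishly. After the key step two methylations and a double debenzylation remain.
- Comparison: the chosen route needs two steps after its key step and none of these adjustments, because the quinone already has the three methyl ethers in place and the free 6-OH arises from the quinone oxidation level.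

Key step: step 9

## Route

Assumption: rotation about the C2–C1' bond of 18 is taken as free at room temperature, so the target is treated as achiral and no step has to control stereochemistry.

Step 1
Reactants: 1 1,2,4-trimethoxybenzene
Product: 4 2,3,6-trimethoxyphenol, via (2,3,6-trimethoxyphenyl)lithium 2 (not isolated), via dimethyl (2,3,6-trimethoxyphenyl)boronate 3 (not isolated)
Conditions: n-BuLi, TMEDA, THF, 0 °C; B(OMe)3, −78 → 25 °C; AcOH, H2O2 (30 %), 0 → 25 °C
Reagents that add atoms: hydrogen peroxide, OO
Why: Directed ortho-metalation: the C3–H of 1 lies between two methoxy groups and is the most acidic and best coordinated site, so lithiation should be regioselective. Borylation and peroxide oxidation (aryl shift from boron to oxygen) turn the C–Li bond into the C–OH bond.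

Step 2
Reactants: 4 2,3,6-trimethoxyphenol
Product: 5 2,3,5-trimethoxy-1,4-benzoquinone
Conditions: (KO3S)2NO, KH2PO4, H2O/acetone, 0 → 25 °C
Reagents that add atoms: potassium nitrosodisulfonate (KO3S)2NO, [K+].[K+].[O]N(S(=O)(=O)[O-])S(=O)(=O)[O-]
Why: Teuber oxidation: the phenoxyl radical of 4 is trapped by a second nitroxyl radical at its only free para position, and loss of imidodisulfonate gives the para-quinone. Both ortho positions are blocked by methoxy groups, and the buffer protects the vinylogous-ester methoxy groups of 5 from hydrolysis.

Step 3
Reactants: 6 3-methoxyphenol
Product: 7 1-methoxy-3-(methoxymethoxy)benzene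
Conditions: MOMCl, i-Pr2NEt, CH2Cl2, 0 → 25 °C
Reagents that add atoms: chloromethyl methyl ether, COCCl
Why: O-Alkylation of the phenol (Williamson type) should be clean. The MOM ether is installed as the directing group for the next step.

Step 4
Reactants: 7 1-methoxy-3-(methoxymethoxy)benzene
Product: 9 2-iodo-1-methoxy-3-(methoxymethoxy)benzene, via [2-methoxy-6-(methoxymethoxy)phenyl]lithium 8 (not isolated)
Conditions: n-BuLi, THF, 0 °C; I2, −78 → 25 °C; Na2S2O3 (aq)
Reagents that add atoms: iodine, II
Why: Directed ortho-metalation: the C2–H between OMOM and OMe is acidified and chelated by both groups, so lithiation should occur there and not para to oxygen, where electrophilic iodination of 6 itself would go. Iodinolysis of the C–Li bond then places the iodine.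

Step 5
Reactants: 9 2-iodo-1-methoxy-3-(methoxymethoxy)benzene
Product: 10 2-iodo-3-methoxyphenol
Conditions: HCl (3 M), MeOH, 50 °C
Reagents that add atoms: none
Why: Acid-catalysed acetal cleavage; the aryl methyl ether and the C–I bond are inert to dilute acid in methanol.

Step 6
Reactants: 10 2-iodo-3-methoxyphenol
Product: 11 2-iodo-3-methoxyphenyl acetate
Conditions: Ac2O, pyridine, DMAP (cat.), CH2Cl2, 0 → 25 °C
Reagents that add atoms: acetic anhydride, CC(=O)OC(C)=O
Why: Acylation of the phenol under nucleophilic catalysis. The acetate keeps the ortho oxygen from cyclising onto the alkyne during the coupling, offers no weak C–H bond in the photochemical step, and is removable by mild base at the end.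

Step 7
Reactants: 11 2-iodo-3-methoxyphenyl acetate; 12 propargyl alcohol (prop-2-yn-1-ol)
Product: 13 2-(3-hydroxyprop-1-yn-1-yl)-3-methoxyphenyl acetate
Conditions: PdCl2(PPh3)2 (cat.), CuI (cat.), Et3N, THF, 25 → 40 °C, Ar
Reagents that add atoms: none
Why: Sonogashira coupling: zerovalent palladium formed in situ inserts into the C–I bond, the acetylide formed from 12 and CuI transmetalates, and reductive elimination forms the aryl–alkyne bond. Aryl iodides couple under mild conditions even when di-ortho-substituted, and the low temperature should keep the aryl acetate intact.

Step 8
Reactants: 13 2-(3-hydroxyprop-1-yn-1-yl)-3-methoxyphenyl acetate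
Product: 14 3-methoxy-2-(3-oxoprop-1-yn-1-yl)phenyl acetate
Conditions: MnO2 (activated, excess), CH2Cl2, 25 °C
Reagents that add atoms: none
Why: Selective oxidation of an activated (propargylic) primary alcohol by MnO2 should stop at the aldehyde and leave the acetate untouched. The ynal is to be used promptly.

Step 9
Reactants: 5 2,3,5-trimethoxy-1,4-benzoquinone; 14 3-methoxy-2-(3-oxoprop-1-yn-1-yl)phenyl acetate
Product: 15 2-[3-(2,5-dihydroxy-3,4,6-trimethoxyphenyl)-3-oxoprop-1-yn-1-yl]-3-methoxyphenyl acetate
Conditions: hν (blue LEDs, visible light only), PhCF3 (degassed), Ar, 20 °C
Reagents that add atoms: none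
Why: Proposed new method: the closest known reaction is the photo-Friedel–Crafts acylation of 1,4-quinones with aliphatic, aromatic and α,β-unsaturated aldehydes, extended here to a 2-ynal and to a trialkoxy quinone. Visible light should excite only the yellow quinone 5 (14 is expected to absorb only in the ultraviolet), and the quinone triplet abstracts the formyl hydrogen of 14 to give a semiquinone and an alkynoyl radical. The alkynoyl radical should not lose CO, because that would leave an sp-hybridised alkynyl radical, so it should persist long enough to form the C–C bond. That bond, formed by recombination of the radical pair or by addition of the acyl radical to ground-state 5, can arise only at C6 of the quinone, the single ring carbon bearing hydrogen, and enolisation of the acylated ene-dione gives hydroquinone 15. No ring is closed and no stereocentre is formed in this step. The step needs C-acylation over O-acylation, which the aromatic, hydrogen-bonded acylhydroquinone favours, and it needs abstraction from the CHO group to outrun abstraction elsewhere and [2+2] addition to the alkyne. The acetate, unlike a benzyl or acetal group, has no weak C–H bond, and the acyl-conjugated alkyne is a poor partner for the electrophilic excited quinone. Remaining 5 should not oxidise 15, because the acyl group makes 15 the harder hydroquinone to oxidise.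

Step 10
Reactants: 15 2-[3-(2,5-dihydroxy-3,4,6-trimethoxyphenyl)-3-oxoprop-1-yn-1-yl]-3-methoxyphenyl acetate
Product: 18 6-hydroxy-2-(2-hydroxy-6-methoxyphenyl)-5,7,8-trimethoxy-4H-chromen-4-one, via diethylamino enone 16 (not isolated), via 2'-O-acetylflavone 17 (not isolated)
Conditions: Et2NH, EtOH, Ar, 25 → 60 °C; then K2CO3, MeOH, 25 °C; NH4Cl (aq)
Reagents that add atoms: none
Why: Conjugate addition of the amine to the ynone gives enaminone 16, and the C8a hydroxyl, the only one ortho to the carbonyl, displaces the amine by addition–elimination at C2 (6-endo-trig) to give flavone 17. This path cannot give the five-membered aurone ring that direct phenoxide attack on the ynone (5-exo-dig) could give. Carbonate in methanol then removes the aryl acetate by transesterification without touching the methyl ethers; acetate lost earlier to the amine leads to the same product.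

## Compound list

1 | 1,2,4-trimethoxybenzene | COc1ccc(OC)c(OC)c1 | starting material
2 | (2,3,6-trimethoxyphenyl)lithium | COc1ccc(OC)c(OC)c1[Li] | intermediate
3 | dimethyl (2,3,6-trimethoxyphenyl)boronate | COB(OC)c1c(OC)ccc(OC)c1OC | intermediate
4 | 2,3,6-trimethoxyphenol | COc1ccc(OC)c(OC)c1O | intermediate
5 | 2,3,5-trimethoxy-1,4-benzoquinone | COC1=CC(=O)C(OC)=C(OC)C1=O | intermediate
6 | 3-methoxyphenol | COc1cccc(O)c1 | starting material
7 | 1-methoxy-3-(methoxymethoxy)benzene | COCOc1cccc(OC)c1 | intermediate
8 | [2-methoxy-6-(methoxymethoxy)phenyl]lithium | [Li]c1c(OC)cccc1OCOC | intermediate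
9 | 2-iodo-1-methoxy-3-(methoxymethoxy)benzene | COCOc1cccc(OC)c1I | intermediate
10 | 2-iodo-3-methoxyphenol | COc1cccc(O)c1I | intermediate
11 | 2-iodo-3-methoxyphenyl acetate | CC(=O)Oc1cccc(OC)c1I | intermediate
12 | propargyl alcohol (prop-2-yn-1-ol) | C#CCO | starting material
13 | 2-(3-hydroxyprop-1-yn-1-yl)-3-methoxyphenyl acetate | CC(=O)Oc1cccc(OC)c1C#CCO | intermediate
14 | 3-methoxy-2-(3-oxoprop-1-yn-1-yl)phenyl acetate (3-[2-(acetyloxy)-6-methoxyphenyl]prop-2-ynal) | CC(=O)Oc1cccc(OC)c1C#CC=O | intermediate
15 | 2-[3-(2,5-dihydroxy-3,4,6-trimethoxyphenyl)-3-oxoprop-1-yn-1-yl]-3-methoxyphenyl acetate | CC(=O)Oc1cccc(OC)c1C#CC(=O)c1c(O)c(OC)c(OC)c(O)c1OC | intermediate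
16 | 2-[(1E)-1-(diethylamino)-3-(2,5-dihydroxy-3,4,6-trimethoxyphenyl)-3-oxoprop-1-en-1-yl]-3-methoxyphenyl acetate (either alkene isomer closes the ring) | CCN(CC)/C(c1c(OC)cccc1OC(C)=O)=C/C(=O)c1c(O)c(OC)c(OC)c(O)c1OC | intermediate
17 | 2-(6-hydroxy-5,7,8-trimethoxy-4-oxo-4H-chromen-2-yl)-3-methoxyphenyl acetate | CC(=O)Oc1cccc(OC)c1-c1cc(=O)c2c(OC)c(O)c(OC)c(OC)c2o1 | intermediate
18 | 6-hydroxy-2-(2-hydroxy-6-methoxyphenyl)-5,7,8-trimethoxy-4H-chromen-4-one (6,2'-dihydroxy-5,7,8,6'-tetramethoxyflavone) | COc1cccc(O)c1-c1cc(=O)c2c(OC)c(O)c(OC)c(OC)c2o1 | target

## Step count and risk

Total step count: 10. Longest linear sequence: 8 steps (steps 3, 4, 5, 6, 7, 8, 9, 10, from 6 to 18); the quinone branch (steps 1 and 2) joins at step 9.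

**Step 9 (key step, proposed new method).** The most likely failure is unproductive decay or diversion of the excited quinone. Three methoxy donors give its lowest triplet charge-transfer character and lower its power to abstract hydrogen. Then [2+2] photocycloaddition to the aryl alkyne, O-acylation, photoreduction by abstraction from methoxy groups, or slow polymerisation of the ynal under long irradiation could overtake C-acylation. The fallback is ionic, uses known chemistry, sets out from 5 and 14 and comes back to the route at 15. Quinone 5 would be reduced with Na2S2O4 to 2,3,5-trimethoxybenzene-1,4-diol F1, and both hydroxyls protected (MOMCl, i-Pr2NEt) to give 1,3,4-trimethoxy-2,5-bis(methoxymethoxy)benzene F2. Directed lithiation of F2 at its only ring C–H (n-BuLi, THF, 0 °C) would give [2,4,5-trimethoxy-3,6-bis(methoxymethoxy)phenyl]lithium F3, and transmetalation with MgBr2·OEt2 would give bromo[2,4,5-trimethoxy-3,6-bis(methoxymethoxy)phenyl]magnesium F4, chosen so that the nucleophile adds to the aldehyde and spares the aryl acetate. Addition of F4 to 14 at −78 °C and aqueous work-up would give the racemic propargylic alcohol 2-{3-hydroxy-3-[2,4,5-trimethoxy-3,6-bis(methoxymethoxy)phenyl]prop-1-yn-1-yl}-3-methoxyphenyl acetate F5. MnO2 oxidation would give the ynone 3-methoxy-2-{3-oxo-3-[2,4,5-trimethoxy-3,6-bis(methoxymethoxy)phenyl]prop-1-yn-1-yl}phenyl acetate F6, and CF3CO2H in wet CH2Cl2 would remove both MOM groups to give 15. Any 17 formed by acid-promoted closure at that stage is also on the route.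

**Step 10.** The most likely failures are air oxidation of the electron-rich hydroquinone under the basic amine conditions before the ring has closed, and a stalled addition–elimination, because the carbon under attack carries a di-ortho-substituted aryl group. The fallback closes ring C by carbonyl condensation under acid, where the hydroquinone is not oxidised. It sets out from 15 (through enaminone 16, formed as in step 10) and comes back at 17. Aqueous HCl in THF would hydrolyse 16 to the 1,3-diketone 2-[3-(2,5-dihydroxy-3,4,6-trimethoxyphenyl)-3-oxopropanoyl]-3-methoxyphenyl acetate F7. Catalytic H2SO4 in AcOH at 25–50 °C would then cyclodehydrate F7 to 17; the acetate is kept on ring B so that only the ring A hydroxyl can condense. The K2CO3/MeOH stage of step 10 then gives 18.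

**Step 7.** The most likely failure is acyl transfer from the aryl acetate to the propargylic hydroxyl or to the amine during a sluggish coupling of the hindered iodide. The freed phenol oxygen would then add to the ortho alkyne under the PdCl2(PPh3)2/CuI conditions, and 12 would dimerise oxidatively. The fallback brings in the three-carbon unit without a free hydroxyl and already at the aldehyde oxidation level. It sets out from 11 and comes back at 14, so that step 8 is not needed. Coupling of 11 with 3,3-diethoxyprop-1-yne (PdCl2(PPh3)2, CuI, i-Pr2NH, THF) would give 2-(3,3-diethoxyprop-1-yn-1-yl)-3-methoxyphenyl acetate F8. Aqueous formic acid at 25 °C would then hydrolyse the diethyl acetal to 14 while the aryl acetate survives.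

**Step 2.** The most likely failures are over-oxidation and hydrolytic loss of methoxy groups from the vinylogous-ester quinone in the aqueous medium, or oxidative coupling of the phenoxyl radical. The fallback introduces the para heteroatom as nitrogen. It sets out from 4 and comes back at 5. Azo coupling of 4 with benzenediazonium tetrafluoroborate at pH 9 would give 2,3,6-trimethoxy-4-[(E)-phenyldiazenyl]phenol F9. Na2S2O4 would reduce F9 to 4-amino-2,3,6-trimethoxyphenol F10, and FeCl3 in dilute HCl would oxidise F10 to quinone 5.

## Further compounds

F1 | step 9 | 2,3,5-trimethoxybenzene-1,4-diol | COc1cc(O)c(OC)c(OC)c1O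
F2 | step 9 | 1,3,4-trimethoxy-2,5-bis(methoxymethoxy)benzene | COCOc1cc(OC)c(OCOC)c(OC)c1OC
F3 | step 9 | [2,4,5-trimethoxy-3,6-bis(methoxymethoxy)phenyl]lithium | [Li]c1c(OCOC)c(OC)c(OC)c(OCOC)c1OC
F4 | step 9 | bromo[2,4,5-trimethoxy-3,6-bis(methoxymethoxy)phenyl]magnesium | Br[Mg]c1c(OCOC)c(OC)c(OC)c(OCOC)c1OC
F5 | step 9 | 2-{3-hydroxy-3-[2,4,5-trimethoxy-3,6-bis(methoxymethoxy)phenyl]prop-1-yn-1-yl}-3-methoxyphenyl acetate (racemic) | CC(=O)Oc1cccc(OC)c1C#CC(O)c1c(OCOC)c(OC)c(OC)c(OCOC)c1OC
F6 | step 9 | 3-methoxy-2-{3-oxo-3-[2,4,5-trimethoxy-3,6-bis(methoxymethoxy)phenyl]prop-1-yn-1-yl}phenyl acetate | CC(=O)Oc1cccc(OC)c1C#CC(=O)c1c(OCOC)c(OC)c(OC)c(OCOC)c1OC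
F7 | step 10 | 2-[3-(2,5-dihydroxy-3,4,6-trimethoxyphenyl)-3-oxopropanoyl]-3-methoxyphenyl acetate | CC(=O)Oc1cccc(OC)c1C(=O)CC(=O)c1c(O)c(OC)c(OC)c(O)c1OC
F8 | step 7 | 2-(3,3-diethoxyprop-1-yn-1-yl)-3-methoxyphenyl acetate | CCOC(OCC)C#Cc1c(OC)cccc1OC(C)=O
F9 | step 2 | 2,3,6-trimethoxy-4-[(E)-phenyldiazenyl]phenol | COc1cc(/N=N/c2ccccc2)c(OC)c(OC)c1O
F10 | step 2 | 4-amino-2,3,6-trimethoxyphenol | COc1cc(N)c(OC)c(OC)c1O
A1 | alternative 1 | 6-(benzyloxy)-2-[2-(benzyloxy)-6-methoxyphenyl]-5,7,8-trimethoxy-4H-chromen-4-one | COc1cccc(OCc2ccccc2)c1-c1cc(=O)c2c(OC)c(OCc3ccccc3)c(OC)c(OC)c2o1
A2 | alternative 1 | 4-(benzyloxy)-2-iodo-3,5,6-trimethoxyphenol | Oc1c(I)c(OC)c(OCc2ccccc2)c(OC)c1OC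
A3 | alternative 1 | 1-(benzyloxy)-2-ethynyl-3-methoxybenzene | C#Cc1c(OC)cccc1OCc1ccccc1
A4 | alternative 1 | carbon monoxide | [C-]#[O+]
A5 | alternative 2 | 2-{3-[2-(benzyloxy)-6-methoxyphenyl]-1-(tert-butyldimethylsilyloxy)prop-2-yn-1-yl}-3,5,6-trimethoxybenzene-1,4-diol (racemic) | Oc1c(OC)c(OC)c(O)c(OC)c1C(O[Si](C)(C)C(C)(C)C)C#Cc1c(OC)cccc1OCc1ccccc1
A6 | alternative 2 | 4-{5-[2-(benzyloxy)-6-methoxyphenyl]-3-(tert-butyldimethylsilyloxy)-1-methoxypent-1-en-4-yn-2-yl}-4-hydroxy-2,3-dimethoxycyclobut-2-en-1-one (configuration not specified) | COC=C(C(O[Si](C)(C)C(C)(C)C)C#Cc1c(OC)cccc1OCc1ccccc1)C1(O)C(OC)=C(OC)C1=O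
A7 | alternative 2 | dimethyl squarate (3,4-dimethoxycyclobut-3-ene-1,2-dione) | COC1=C(OC)C(=O)C1=O
A8 | alternative 2 | {5-[2-(benzyloxy)-6-methoxyphenyl]-3-(tert-butyldimethylsilyloxy)-1-methoxypent-1-en-4-yn-2-yl}lithium (configuration not specified) | [Li]C(=COC)C(O[Si](C)(C)C(C)(C)C)C#Cc1c(OC)cccc1OCc1ccccc1
A9 | alternative 3 | 6-(benzyloxy)-2-[2-(benzyloxy)-6-methoxyphenyl]-5,7-dihydroxy-8-methoxy-4H-chromen-4-one | COc1cccc(OCc2ccccc2)c1-c1cc(=O)c2c(O)c(OCc3ccccc3)c(O)c(OC)c2o1
A10 | alternative 3 | methyl 2-(benzyloxy)-4-{6-[2-(benzyloxy)-6-methoxyphenyl]-4-oxo-4H-pyran-2-yl}-4-methoxy-3-oxobutanoate (configuration not specified) | COC(=O)C(OCc1ccccc1)C(=O)C(OC)c1cc(=O)cc(o1)-c1c(OC)cccc1OCc1ccccc1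
A11 | alternative 3 | lithium bis(trimethylsilyl)amide | [Li]N([Si](C)(C)C)[Si](C)(C)C
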